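The synthesis rests on cutting two bonds at the vicinal pair of the cyclohexane ring: C2–CH2 of the 3-oxobutyl arm and C1–C(=O) of the acyl chain. The key step exploits three features. The arm (C2) and the acyl group (quaternary C1) are trans, C2 adjoins the C3 gem-dimethyl carbon, and C6 is a bare methylene that can carry a temporary carbonyl. With C6=O in place, enantioselective β-addition at C2 and α-aldol trapping at C1 join three fragments, form both bonds and set both stereocentres in one operation. The precursors are 2,4,4-trimethylcyclohex-2-enone, a ketal-masked 3-oxobutyl Grignard reagent and a geraniol-derived, silyl-protected C7 aldehyde. Deoxygenation at C6, carbinol oxidation and unmasking follow.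

Key step: step 5

Ring numbering used throughout: C1 = quaternary carbon (CH3, acyl), C2 = CH bearing the arm, C3 = CMe2, C4–C6 = CH2 (C6 next to C1). The target is (1R,2R), with arm and acyl group trans, the C1 methyl cis to the arm, and an E alkene.

Assumption: the sense of induction of the ferrocenyl diphosphine on the trimethylcyclohexenone cannot be derived safely from simpler enones. Both ligand antipodes are commercial, and the antipode used in step 5 is whichever one directs the alkyl group to the Re face of C2.

Step 1
Reactants: 1 geraniol [(E)-3,7-dimethylocta-2,6-dien-1-ol]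
Product: 2 geranyl tert-butyldimethylsilyl ether
Conditions: TBSCl, imidazole, CH2Cl2, 0 °C → rt
Reagents that add atoms: tert-butyldimethylsilyl chloride, CC(C)(C)[Si](C)(C)Cl
Why: Imidazole-promoted silylation of a primary allylic alcohol is routine, and a silyl ether is preferred to the final acetate here because it is inert both to the Grignard reagent and to copper-catalysed allylic substitution in step 5.

Step 2
Reactants: 2 geranyl tert-butyldimethylsilyl ether
Product: 3 6,7-epoxygeranyl tert-butyldimethylsilyl ether (racemic at the oxirane CH; E alkene retained)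
Conditions: mCPBA (1.0 equiv), CH2Cl2, −20 → 0 °C
Reagents that add atoms: 3-chloroperbenzoic acid, OOC(=O)c1cccc(Cl)c1
Why: In the Prilezhaev epoxidation the more nucleophilic alkene reacts first, so one equivalent of peracid should take the remote 6,7-alkene rather than the 2,3-alkene, which the allylic oxygen deactivates inductively; the new stereocentre is racemic and is destroyed in step 3.

Step 3
Reactants: 3 6,7-epoxygeranyl tert-butyldimethylsilyl ether
Product: 5 (E)-6-(tert-butyldimethylsilyloxy)-4-methylhex-4-enal, via 6,7-diol 4 (not isolated)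
Conditions: H5IO6 (1.1 equiv), THF/Et2O, 0 °C
Reagents that add atoms: water, O (supplied by H5IO6; its oxygen enters diol 4 at the tertiary carbon and leaves with the acetone)
Why: Periodic acid opens the epoxide to the vicinal diol and cleaves it at once (Malaprade glycol cleavage), leaving the E-2,3-alkene untouched, and a primary TBS ether tolerates the short contact at 0 °C.

Step 4
Reactants: 6 2-(2-bromoethyl)-2-methyl-1,3-dioxolane
Product: 7 [2-(2-methyl-1,3-dioxolan-2-yl)ethyl]magnesium bromide (titrated solution)
Conditions: Mg turnings, I2 (crystal), THF (concentrated), 20–25 °C; titrated, diluted with t-BuOMe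
Reagents that add atoms: magnesium, [Mg]
Why: Grignard formation by magnesium insertion into a primary alkyl bromide is routine; the temperature is capped because β-ketal Grignard reagents fragment on warming, and dilution with t-BuOMe keeps the THF content of step 5 low.

Step 5
Reactants: 7 [2-(2-methyl-1,3-dioxolan-2-yl)ethyl]magnesium bromide; 8 2,4,4-trimethylcyclohex-2-en-1-one; 5 (E)-6-(tert-butyldimethylsilyloxy)-4-methylhex-4-enal
Product: 11 aldol adduct (2R,3R)-2-[(E)-6-(tert-butyldimethylsilyloxy)-1-hydroxy-4-methylhex-4-en-1-yl]-2,4,4-trimethyl-3-[2-(2-methyl-1,3-dioxolan-2-yl)ethyl]cyclohexan-1-one (either carbinol epimer), via magnesium enolate 9 (not isolated), via magnesium aldolate 10 (not isolated)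
Conditions: CuBr·SMe2 (10 mol %), 1-[2-(diphenylphosphino)ferrocenyl]ethyldicyclohexylphosphine (Josiphos, 12 mol %, antipode chosen to give 11), t-BuOMe, −78 °C; 7 (0.95 equiv) added slowly, −78 → −40 °C; 5 (1.1 equiv), −78 °C; sat. aq NH4Cl, −78 °C → rt
Reagents that add atoms: none
Why: The ligated monovalent copper bromide is transmetallated by 7 and binds the C1=C2 π bond of 8; oxidative addition at C2 to a trivalent copper species and reductive elimination form the C2–CH2 bond and release the C1=C6 bromomagnesium enolate 9, which adds through C1 to aldehyde 5 in a closed, magnesium-bridged Zimmerman–Traxler transition state to give aldolate 10, and no ring is closed. The closest known reaction type is the copper-catalysed asymmetric conjugate addition of Grignard reagents to cyclic enones (α-methyl members included) with trapping of the magnesium enolate by an electrophile, and 8 is a crowded member of that class because C2 is neopentylic. C2 is controlled by the ligand, which must deliver the alkyl group to the Re face to give the (R) centre. C1 is controlled by the substrate: allylic 1,2-strain with the C1 methyl holds the new arm pseudoaxial, so axial attack on the aldehyde takes the opposite face and places the carbinol chain trans and the methyl cis to the arm, which is also the more stable isomer (both large groups equatorial after ring flip) should the aldol equilibrate. The carbinol centre needs no control because step 8 erases it. The step needs 1,4-addition rather than 1,2-addition or deprotonation at C5, the only acidic site of 8 (secured by copper catalysis, slow addition and low temperature), retention of the enolate regiochemistry (fixed by the addition and trapped cold), and no loss of 5 to free Grignard reagent (7 is the limiting component).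

Step 6
Reactants: 11 aldol adduct
Product: 12 C6 tosylhydrazone of 11 (C1, C2, carbinol, ketal and silyl ether unchanged)
Conditions: TsNHNH2 (1.5 equiv), 4 Å MS, EtOH, 55 °C
Reagents that add atoms: p-toluenesulfonyl hydrazide, Cc1ccc(cc1)S(=O)(=O)NN
Why: In this hydrazone condensation only the C6 carbonyl is free and its C5 flank is open, while neutral conditions avoid retro-aldol cleavage at C1 and acid-induced ketal exchange.

Step 7
Reactants: 12 C6 tosylhydrazone
Product: 15 (E)-6-(tert-butyldimethylsilyloxy)-4-methyl-1-{(1R,2R)-1,3,3-trimethyl-2-[2-(2-methyl-1,3-dioxolan-2-yl)ethyl]cyclohexyl}hex-4-en-1-ol (either carbinol epimer), via tosylhydrazine 13 (not isolated), via diazene 14 (not isolated)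
Conditions: catecholborane (3.5 equiv), CHCl3, −10 → 0 °C; NaOAc·3H2O, reflux
Reagents that add atoms: none
Why: In this catecholborane variant of the Caglioti tosylhydrazone reduction, hydride adds to C=N (one further equivalent is consumed by the O–H), acetate triggers loss of sulfinate, and the diazene extrudes N2 to leave the C6 methylene; silyl ether, ketal and trisubstituted alkene are inert to catecholborane at this temperature, and C1 and C2 are not involved.

Step 8
Reactants: 15 carbinol
Product: 16 (E)-6-(tert-butyldimethylsilyloxy)-4-methyl-1-{(1R,2R)-1,3,3-trimethyl-2-[2-(2-methyl-1,3-dioxolan-2-yl)ethyl]cyclohexyl}hex-4-en-1-one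
Conditions: Dess–Martin periodinane (1.3 equiv), pyridine, CH2Cl2, 0 °C → rt
Reagents that add atoms: none
Why: Dess–Martin oxidation handles hindered secondary alcohols, the pyridine buffer protects ketal and silyl ether, both carbinol epimers converge on one ketone, and the quaternary α-carbon C1 cannot epimerise.

Step 9
Reactants: 16 silyl ether ketal ketone
Product: 17 (E)-6-hydroxy-4-methyl-1-[(1R,2R)-1,3,3-trimethyl-2-(3-oxobutyl)cyclohexyl]hex-4-en-1-one
Conditions: 1 M aq HCl, THF, 0 °C → rt
Reagents that add atoms: water, O
Why: Acid-catalysed ketal hydrolysis and acidic desilylation of the primary silyl ether run in the same pot and save a separate fluoride step; the medium is too mild for allylic ionisation, and the shielded C1 acyl ketone is a poor acceptor for an intramolecular aldol reaction.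

Step 10
Reactants: 17 hydroxy diketone
Product: 18 (2E)-3-methyl-6-oxo-6-[(1R,2R)-1,3,3-trimethyl-2-(3-oxobutyl)cyclohexyl]hex-2-en-1-yl acetate (target)
Conditions: Ac2O, pyridine, DMAP (cat.), CH2Cl2, 0 °C → rt
Reagents that add atoms: acetic anhydride, CC(=O)OC(C)=O
Why: DMAP-catalysed acetylation of the only hydroxyl group, a primary allylic alcohol, completes the target without touching a stereocentre or the alkene geometry.

Compound list
1 | geraniol | CC(C)=CCC/C(C)=C/CO | starting material
2 | geranyl tert-butyldimethylsilyl ether | CC(C)=CCC/C(C)=C/CO[Si](C)(C)C(C)(C)C | intermediate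
3 | 6,7-epoxygeranyl tert-butyldimethylsilyl ether (racemic at the oxirane CH) | CC1(C)OC1CC/C(C)=C/CO[Si](C)(C)C(C)(C)C | intermediate
4 | (E)-8-(tert-butyldimethylsilyloxy)-2,6-dimethyloct-6-ene-2,3-diol (not isolated) | CC(C)(O)C(O)CC/C(C)=C/CO[Si](C)(C)C(C)(C)C | intermediate
5 | (E)-6-(tert-butyldimethylsilyloxy)-4-methylhex-4-enal | O=CCC/C(C)=C/CO[Si](C)(C)C(C)(C)C | intermediate
6 | 2-(2-bromoethyl)-2-methyl-1,3-dioxolane | CC1(CCBr)OCCO1 | starting material
7 | [2-(2-methyl-1,3-dioxolan-2-yl)ethyl]magnesium bromide | CC1(CC[Mg]Br)OCCO1 | intermediate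
8 | 2,4,4-trimethylcyclohex-2-en-1-one | CC1=CC(C)(C)CCC1=O | starting material
9 | bromomagnesium (3R)-2,4,4-trimethyl-3-[2-(2-methyl-1,3-dioxolan-2-yl)ethyl]cyclohex-1-en-1-olate (not isolated) | CC1(CC[C@@H]2C(C)(C)CCC(O[Mg]Br)=C2C)OCCO1 | intermediate
10 | bromomagnesium aldolate of 11 (not isolated) | CC1(CC[C@@H]2C(C)(C)CCC(=O)[C@@]2(C)C(O[Mg]Br)CC/C(C)=C/CO[Si](C)(C)C(C)(C)C)OCCO1 | intermediate
11 | aldol adduct, ring ketone at C6, carbinol chain trans to the arm, carbinol carbon unassigned | CC1(CC[C@@H]2C(C)(C)CCC(=O)[C@@]2(C)C(O)CC/C(C)=C/CO[Si](C)(C)C(C)(C)C)OCCO1 | intermediate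
12 | C6 tosylhydrazone of 11 | CC1(CC[C@@H]2C(C)(C)CCC(=NNS(=O)(=O)c3ccc(C)cc3)[C@@]2(C)C(O)CC/C(C)=C/CO[Si](C)(C)C(C)(C)C)OCCO1 | intermediate
13 | C6 tosylhydrazine from hydride addition to 12 (boron-bound at N and O in the flask, written in its N–H/O–H form; not isolated) | CC1(CC[C@@H]2C(C)(C)CCC(NNS(=O)(=O)c3ccc(C)cc3)[C@@]2(C)C(O)CC/C(C)=C/CO[Si](C)(C)C(C)(C)C)OCCO1 | intermediate
14 | C6 alkyl diazene (not isolated) | CC1(CC[C@@H]2C(C)(C)CCC(N=N)[C@@]2(C)C(O)CC/C(C)=C/CO[Si](C)(C)C(C)(C)C)OCCO1 | intermediate
15 | deoxygenated carbinol (C6 = CH2) | CC1(CC[C@@H]2C(C)(C)CCC[C@@]2(C)C(O)CC/C(C)=C/CO[Si](C)(C)C(C)(C)C)OCCO1 | intermediate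
16 | side-chain ketone, ketal and silyl ether in place | CC1(CC[C@@H]2C(C)(C)CCC[C@@]2(C)C(=O)CC/C(C)=C/CO[Si](C)(C)C(C)(C)C)OCCO1 | intermediate
17 | hydroxy diketone | CC(=O)CC[C@@H]1C(C)(C)CCC[C@@]1(C)C(=O)CC/C(C)=C/CO | intermediate
18 | CNP0326957.1 | CC(=O)CC[C@@H]1C(C)(C)CCC[C@@]1(C)C(=O)CC/C(C)=C/COC(C)=O | target

Total step count: 10. Longest linear sequence: 9 steps (1–3 and 5–10, from geraniol).

Steps most likely to fail

Step 5.
- **Risk:** Copper-mediated transfer to the neopentylic C2 may be slow. Direct 1,2-addition, deprotonation at C5 or a poorly face-selective background reaction could then take over.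
- **Risk:** The face of C1 anti to the arm still carries the axial C3 methyl in a 1,3-relationship. The crowded enolate may therefore abstract an α-proton from the aldehyde, or the aldolate may revert before the quench.
- **Fallback:** The two bond formations are separated, setting out from 7 and 8. The same chiral copper catalyst is used in the presence of Me3SiCl, which accelerates the 1,4-addition and captures the product as the trimethylsilyl enol ether F1. This compound is isolated, freed from copper, magnesium salts and any 1,2-adduct, and checked for enantiomeric purity. MeLi in THF cleaves the O–Si bond to the regiodefined lithium enolate F2, and MgBr2·OEt2 converts it into magnesium enolate 9, now free of Grignard reagent. The route is rejoined at 9, which is treated with 5 as in step 5.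

Step 6.
- **Risk:** Condensation at a carbonyl flanked by the quaternary C1 may be slow. Prolonged heating invites retro-aldol cleavage or attack of the hydrazide at the ketal carbon.
- **Fallback:** Deoxygenation goes through the enol triflate, which needs only deprotonation at the open C5 flank and sets out from 11. N-(trimethylsilyl)imidazole caps the carbinol as the trimethylsilyl ether F3, which blocks retro-aldol under base. KN(SiMe3)2 in THF at −78 °C gives the potassium enolate F4, and PhNTf2 converts it into the C5=C6 enol triflate F5. Pd(OAc)2/PPh3 with HCO2H/Bu3N in DMF (zerovalent palladium, formate as hydride source) gives the silylated cyclohexene F6. K2CO3 in MeOH removes only the trimethylsilyl group to give the cyclohexene carbinol F7. Hydrogenation over RhCl(PPh3)3 saturates the disubstituted ring alkene and leaves the trisubstituted side-chain alkene, rejoining the route at 15.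

Step 7.
- **Risk:** Hydride transfer to the C=N bond next to C1 may stall. Unreduced hydrazone would then enter the heating stage and decompose by elimination, or the diazene may collapse unselectively.
- **Fallback:** The same hydrazone 12 is used in a Shapiro reaction. Excess n-BuLi (THF/TMEDA, −78 → 0 °C) removes the O–H, the N–H and one C5 proton, and loss of sulfinate and N2 gives the vinyllithium alkoxide F8. A water quench gives the cyclohexene carbinol F7, and hydrogenation over RhCl(PPh3)3 as above returns to the route at 15.

Further compounds
F1 | step 5 | (R)-trimethylsilyl enol ether (C1=C6, OSiMe3 at C6) | CC1(CC[C@@H]2C(C)(C)CCC(O[Si](C)(C)C)=C2C)OCCO1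
F2 | step 5 | lithium enolate (C1=C6) | CC1(CC[C@@H]2C(C)(C)CCC(O[Li])=C2C)OCCO1
F3 | step 6 | trimethylsilyl ether of aldol adduct 11 | CC1(CC[C@@H]2C(C)(C)CCC(=O)[C@@]2(C)C(O[Si](C)(C)C)CC/C(C)=C/CO[Si](C)(C)C(C)(C)C)OCCO1
F4 | step 6 | potassium enolate (C5=C6) of F3 | CC1(CC[C@@H]2C(C)(C)CC=C(O[K])[C@@]2(C)C(O[Si](C)(C)C)CC/C(C)=C/CO[Si](C)(C)C(C)(C)C)OCCO1
F5 | step 6 | C5=C6 enol triflate | CC1(CC[C@@H]2C(C)(C)CC=C(OS(=O)(=O)C(F)(F)F)[C@@]2(C)C(O[Si](C)(C)C)CC/C(C)=C/CO[Si](C)(C)C(C)(C)C)OCCO1
F6 | step 6 | silylated cyclohexene (C5=C6) | CC1(CC[C@@H]2C(C)(C)CC=C[C@@]2(C)C(O[Si](C)(C)C)CC/C(C)=C/CO[Si](C)(C)C(C)(C)C)OCCO1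
F7 | step 6 | cyclohexene carbinol (C5=C6) | CC1(CC[C@@H]2C(C)(C)CC=C[C@@]2(C)C(O)CC/C(C)=C/CO[Si](C)(C)C(C)(C)C)OCCO1
F8 | step 7 | vinyllithium alkoxide (Li at C6) | CC1(CC[C@@H]2C(C)(C)CC=C([Li])[C@@]2(C)C(O[Li])CC/C(C)=C/CO[Si](C)(C)C(C)(C)C)OCCO1
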